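Ring A is built last. Its C4a–C8a edge is the α,β-bond of the lactone carbonyl C1. Its unsubstituted C5–C6–C7–C8 segment, oxygenated at C5 and C8, is succinic anhydride in bis-enol form. One [4+2] union of 2,5-bis(trimethylsilyloxy)furan with an (R)-6-alkyl-5,6-dihydropyran-2-one therefore makes C4a–C5 and C8a–C8. Collapse of the oxygen bridge and enolisation then release the free hydroquinone at the right oxidation level, without oxidant or phenol protection. The dienophile already carries C3 (R), C4' (S) and the succinate, masked as its tert-butyl ester, so only acidolysis follows.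

Key step: step 8

Remark on the chemistry: diene plus alkene already sums to the hydroquinone level once the bridging oxygen leaves as hexamethyldisiloxane. No activating or leaving group is therefore placed on C8a, since it would raise the product to the quinone level and release HX. The weak dienophile is answered by pressure and surplus diene instead.
Remark on the reagent of step 4: the allylborane is defined by its origin, (+)-α-pinene via (−)-Ipc2BOMe, because sign-based names for it are not used uniformly.

Step 1
Reactants: 1 but-3-enylmagnesium bromide; 2 (S)-propylene oxide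
Product: 3 (S)-hept-6-en-2-ol
Conditions: CuI (10 mol%), THF, −30 → 0 °C; sat. aq NH4Cl
Reagents that add atoms: none
Why: Copper-catalysed Grignard opening of a terminal epoxide is an SN2 attack at the unsubstituted carbon, so the C–O stereocentre of 2 is untouched and becomes C4' (S).

Step 2
Reactants: 3 (S)-hept-6-en-2-ol; 4 mono-tert-butyl succinate
Product: 5 tert-butyl (S)-hept-6-en-2-yl succinate
Conditions: DCC (1.1 equiv), DMAP (10 mol%), CH2Cl2, 0 °C → rt
Reagents that add atoms: none
Why: Steglich esterification acylates at oxygen with retention at C4', installs the differentiated succinate in one operation, and keeps every intermediate up to 20 neutral so that succinic acid from surplus diene can later be washed out with NaHCO3.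

Step 3
Reactants: 5 tert-butyl (S)-hept-6-en-2-yl succinate
Product: 7 tert-butyl (S)-6-oxohexan-2-yl succinate, via secondary ozonide 6 (not isolated)
Conditions: O3, CH2Cl2, −78 °C; PPh3 (1.2 equiv), −78 °C → rt
Reagents that add atoms: ozone, [O-][O+]=O
Why: Ozonolysis with reductive work-up (Criegee mechanism) cleaves the only alkene to the aldehyde and affects neither ester.

Step 4
Reactants: 7 tert-butyl (S)-6-oxohexan-2-yl succinate; 8 allylmagnesium bromide; 9 (−)-B-methoxydiisopinocampheylborane
Product: 12 tert-butyl (2S,6R)-6-hydroxynon-8-en-2-yl succinate, via B-allyldiisopinocampheylborane 10 (not isolated), via homoallyl diisopinocampheylborinate 11 (not isolated)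
Conditions: 9 (1.3 equiv), 8 (1.25 equiv), Et2O, 0 °C → rt; 7, −78 °C; MeOH, NaH2PO4/Na2HPO4 buffer (pH 7), 30% H2O2, 0 °C → rt
Reagents that add atoms: none
Why: Brown asymmetric allylboration runs through a closed Zimmerman–Traxler chair in which the isopinocampheyl groups from (+)-α-pinene steer allyl transfer to the face that gives the (R)-carbinol (future C3) from unbranched aliphatic aldehydes, while the remote C4' has no influence, the slight deficit of 8 keeps free Grignard away from the esters, and the buffered peroxide work-up avoids saponification.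

Step 5
Reactants: 12 tert-butyl (2S,6R)-6-hydroxynon-8-en-2-yl succinate; 13 acryloyl chloride
Product: 14 tert-butyl (2S,6R)-6-(acryloyloxy)non-8-en-2-yl succinate
Conditions: Et3N (2.5 equiv), DMAP (5 mol%), CH2Cl2, 0 °C
Reagents that add atoms: none
Why: DMAP-catalysed acylation with an acid chloride takes place at oxygen, so C3 keeps its configuration.

Step 6
Reactants: 14 tert-butyl (2S,6R)-6-(acryloyloxy)non-8-en-2-yl succinate
Product: 15 tert-butyl (S)-5-[(R)-6-oxo-3,6-dihydro-2H-pyran-2-yl]pentan-2-yl succinate
Conditions: second-generation Grubbs catalyst (H2IMes)(PCy3)Cl2Ru=CHPh (3 mol%), CH2Cl2 (0.005 M), reflux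
Reagents that add atoms: none
Why: Ring-closing metathesis of a homoallyl acrylate is the standard entry to 6-substituted 5,6-dihydropyran-2-ones, with ethene loss driving the six-ring closure, the ring enforcing the Z alkene and dilution suppressing dimerisation.

Step 7
Reactants: 16 succinic anhydride
Product: 17 2,5-bis(trimethylsilyloxy)furan
Conditions: TMSOTf (2.2 equiv), Et3N (2.5 equiv), Et2O, 0 °C → rt; decant from the salt layer; distil under reduced pressure
Reagents that add atoms: trimethylsilyl trifluoromethanesulfonate (TMSOTf), C[Si](C)(C)OS(=O)(=O)C(F)(F)F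
Why: Double enol silylation of the cyclic anhydride (soft enolisation with amine and silyl triflate) gives the known, moisture-sensitive bis(silyl ketene acetal) furan, which is distilled and used at once.

Step 8
Reactants: 15 tert-butyl (S)-5-[(R)-6-oxo-3,6-dihydro-2H-pyran-2-yl]pentan-2-yl succinate; 17 2,5-bis(trimethylsilyloxy)furan
Product: 20 tert-butyl (S)-5-[(R)-5,8-dihydroxy-1-oxoisochroman-3-yl]pentan-2-yl succinate, via oxa-bridged cycloadduct 18 (not isolated), via cis-fused enedione 19 (not isolated)
Conditions: 17 (5 equiv), CH2Cl2 (1 M, filtered through basic Al2O3), PTFE ampoule, 12 kbar, 40 °C, 72 h; then degassed THF–0.5 M aq HCl, Ar, 0 °C → rt; NaHCO3 wash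
Reagents that add atoms: none
Why: Proposed new method: the s-cis-locked, strongly electron-rich furan 17 should add suprafacially through its two silyloxy-bearing carbons to the electron-poor C4a=C8a alkene of 15 in a normal-electron-demand [4+2] cycloaddition, giving the 7-oxabicyclo[2.2.1]heptene 18; mild acid then collapses its bridging bis-ketal with loss of hexamethyldisiloxane to the cyclohex-2-ene-1,4-dione 19, and enolisation of C8a–H (flanked by the C1 and C8 carbonyls) and of C4a–H aromatises ring A without an oxidant. The closest known reaction type is the Diels–Alder/aromatisation sequence of 2,5-bis(silyloxy)furans with doubly activated or unhindered electron-poor alkenes and alkynes, which gives hydroquinones or quinones; a singly activated, β-alkylated δ-lactone lies outside that range, which is why 12 kbar is applied to exploit the strongly negative activation volume of cycloaddition at a temperature the diene survives. Ring A, a six-membered carbocycle, is closed by intermolecular cycloaddition in which C4a–C5 and C8a–C8 form in one event, and the oxygen bridge closed alongside is only transient. The sp3 centres created at C4a, C5, C8 and C8a are all erased on aromatisation, so endo/exo and facial outcomes are immaterial, no permanent stereocentre is made, and the carbinol centres C3 and C4' lie outside the reacting array and keep their configuration. The selectivity required is one of reaction mode, cycloaddition at furan C2/C5 rather than Mukaiyama–Michael addition through furan C3, and it is secured by excluding every Lewis acid and using a weakly polar medium that disfavours a zwitterionic path, while the symmetry of 17 removes any regiochemical question. Surplus diene offsets its slow decay, and the degassed dilute acid is strong enough to open 18 but too weak to cleave the tert-butyl ester or to let 20 oxidise.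

Step 9
Reactants: 20 tert-butyl (S)-5-[(R)-5,8-dihydroxy-1-oxoisochroman-3-yl]pentan-2-yl succinate
Product: 21 aspergimarin B
Conditions: CF3CO2H–CH2Cl2 (1:4), Et3SiH (3 equiv), Ar, 0 °C → rt; evaporate
Reagents that add atoms: none
Why: Acidolysis of the tert-butyl ester (alkyl–oxygen cleavage via the tert-butyl cation) spares the secondary alkyl ester and the lactone, and triethylsilane intercepts the cation by hydride transfer before it can alkylate the electron-rich ring A at C6 or C7.

Compound list
1 | but-3-enylmagnesium bromide | C=CCC[Mg]Br | starting material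
2 | (S)-propylene oxide | C[C@H]1CO1 | starting material
3 | (S)-hept-6-en-2-ol | C[C@@H](CCCC=C)O | intermediate
4 | mono-tert-butyl succinate (4-tert-butoxy-4-oxobutanoic acid) | OC(=O)CCC(=O)OC(C)(C)C | starting material
5 | tert-butyl (S)-hept-6-en-2-yl succinate | C[C@@H](CCCC=C)OC(=O)CCC(=O)OC(C)(C)C | intermediate
6 | tert-butyl (2S)-5-(1,2,4-trioxolan-3-yl)pentan-2-yl succinate, secondary ozonide, both epimers at the trioxolane carbon, formed in the flask | C[C@@H](CCCC1OCOO1)OC(=O)CCC(=O)OC(C)(C)C | intermediate
7 | tert-butyl (S)-6-oxohexan-2-yl succinate | C[C@@H](CCCC=O)OC(=O)CCC(=O)OC(C)(C)C | intermediate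
8 | allylmagnesium bromide | C=CC[Mg]Br | starting material
9 | (−)-B-methoxydiisopinocampheylborane, (−)-Ipc2BOMe, derived from (+)-α-pinene | COB([C@@H]1C[C@@H]2C[C@H]([C@H]1C)C2(C)C)[C@@H]1C[C@@H]2C[C@H]([C@H]1C)C2(C)C | starting material
10 | B-allyldiisopinocampheylborane derived from (+)-α-pinene, formed in the flask | C=CCB([C@@H]1C[C@@H]2C[C@H]([C@H]1C)C2(C)C)[C@@H]1C[C@@H]2C[C@H]([C@H]1C)C2(C)C | intermediate
11 | diisopinocampheylborinate of 12, formed in the flask | C[C@@H](CCC[C@@H](OB([C@@H]1C[C@@H]2C[C@H]([C@H]1C)C2(C)C)[C@@H]1C[C@@H]2C[C@H]([C@H]1C)C2(C)C)CC=C)OC(=O)CCC(=O)OC(C)(C)C | intermediate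
12 | tert-butyl (2S,6R)-6-hydroxynon-8-en-2-yl succinate | C[C@@H](CCC[C@@H](O)CC=C)OC(=O)CCC(=O)OC(C)(C)C | intermediate
13 | acryloyl chloride | C=CC(=O)Cl | starting material
14 | tert-butyl (2S,6R)-6-(acryloyloxy)non-8-en-2-yl succinate | C[C@@H](CCC[C@@H](OC(=O)C=C)CC=C)OC(=O)CCC(=O)OC(C)(C)C | intermediate
15 | tert-butyl (S)-5-[(R)-6-oxo-3,6-dihydro-2H-pyran-2-yl]pentan-2-yl succinate | C[C@@H](CCC[C@@H]1CC=CC(=O)O1)OC(=O)CCC(=O)OC(C)(C)C | intermediate
16 | succinic anhydride | O=C1CCC(=O)O1 | starting material
17 | 2,5-bis(trimethylsilyloxy)furan | C[Si](C)(C)Oc1ccc(O[Si](C)(C)C)o1 | intermediate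
18 | tert-butyl (S)-5-[(3R)-1-oxo-5,8-bis(trimethylsilyloxy)-3,4,4a,5,8,8a-hexahydro-1H-5,8-epoxyisochromen-3-yl]pentan-2-yl succinate, isomer mixture at C4a, C5, C8 and C8a, formed in the flask | C[C@@H](CCC[C@@H]1CC2C(C(=O)O1)C3(O[Si](C)(C)C)C=CC2(O[Si](C)(C)C)O3)OC(=O)CCC(=O)OC(C)(C)C | intermediate
19 | tert-butyl (S)-5-[(3R)-1,5,8-trioxo-3,4,4a,5,8,8a-hexahydro-1H-isochromen-3-yl]pentan-2-yl succinate, cis-fused, formed in the flask | C[C@@H](CCC[C@@H]1CC2C(C(=O)O1)C(=O)C=CC2=O)OC(=O)CCC(=O)OC(C)(C)C | intermediate
20 | tert-butyl (S)-5-[(R)-5,8-dihydroxy-1-oxoisochroman-3-yl]pentan-2-yl succinate | C[C@@H](CCC[C@@H]1Cc2c(O)ccc(O)c2C(=O)O1)OC(=O)CCC(=O)OC(C)(C)C | intermediate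
21 | aspergimarin B, 4-{[(S)-5-[(R)-5,8-dihydroxy-1-oxoisochroman-3-yl]pentan-2-yl]oxy}-4-oxobutanoic acid | C[C@@H](CCC[C@@H]1Cc2c(O)ccc(O)c2C(=O)O1)OC(=O)CCC(=O)O | target

Total step count: 9. Longest linear sequence: 8 steps (1–6, 8, 9); step 7 is a one-step side branch.

Steps most likely to fail

1. Step 8.
- **What may go wrong:** The singly activated, β-alkylated alkene may add so slowly that the diene is first lost to desilylation or silyl migration. Conjugate addition through furan C3 may overtake cycloaddition. The adduct may also revert on decompression before its ketal opens.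
- **Fallback:** This uses known chemistry, in which ring A is bought and the lactone is closed onto it. It sets out from 3 and returns at 21.
- **Epoxide partner:** Alcohol 3 is silylated (TBSCl, imidazole) to (S)-tert-butyl(hept-6-en-2-yloxy)dimethylsilane F1. This is epoxidised with mCPBA to the epimeric oxiranes F2. Jacobsen hydrolytic kinetic resolution [(R,R)-(salen)Co(OAc), salen = N,N'-bis(3,5-di-tert-butylsalicylidene)cyclohexane-1,2-diamine dianion, 0.55 equiv H2O] then leaves the (R)-oxirane F3.
- **Arene partner and coupling:** N,N-Diethyl-2,5-dimethoxybenzamide F4 is made from 2,5-dimethoxybenzoic acid (SOCl2, then Et2NH). Directed ortho-metalation (s-BuLi, TMEDA, THF, −78 °C) between the amide and the 5-methoxy group gives the aryllithium F5. This opens F3 at its CH2 terminus in the presence of BF3·OEt2 to give the hydroxy amide F6.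
- **End game:** Aqueous HCl in dioxane at 80 °C lactonises and desilylates to (R)-3-[(S)-4-hydroxypentyl]-5,8-dimethoxyisochroman-1-one F7. Succinic anhydride 16 with DMAP gives the hemisuccinate F8. BBr3 (CH2Cl2, −78 → 0 °C) then cleaves both aryl methyl ethers to 21.

2. Step 4.
- **What may go wrong:** Reagent control may be incomplete, and an epimer differing only at a centre remote from C4' may resist separation. Removal of the borane residues may also cost material.
- **Fallback:** C3 is set by catalyst-controlled resolution and the lactone is built without allylation or metathesis. It sets out from 5 and returns at 15.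
- **Resolution:** Alkene 5 is epoxidised (mCPBA, CH2Cl2) to the epimeric oxiranes F9. Jacobsen hydrolytic kinetic resolution with (R,R)-(salen)Co(OAc) and 0.55 equiv H2O consumes the (S)-oxirane and leaves tert-butyl (S)-5-[(R)-oxiran-2-yl]pentan-2-yl succinate F10, which is readily parted from polar material.
- **Lactone construction:** Lithiated ethyl propiolate with BF3·OEt2 (THF, −78 °C, Yamaguchi–Hirao alkynylation) opens F10 at its CH2 terminus to the hydroxy ynoate F11. Semihydrogenation (H2, Pd/CaCO3 poisoned with Pb(OAc)2, quinoline) gives the (Z)-hydroxy enoate F12. This lactonises (PPTS, toluene, 80 °C) to 15.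

3. Step 9.
- **What may go wrong:** The tert-butyl cation may escape the scavenger and alkylate ring A, or the hydroquinone may oxidise during acid handling.
- **Fallback:** Ring A is masked by a redox change. It sets out from 20 and returns at 21.
- **Sequence:** Oxidation with Ag2O (Et2O, MgSO4) gives the quinone ester F13, whose electron-poor ring cannot be alkylated. CF3CO2H–CH2Cl2 removes the tert-butyl group to give the quinone acid F14. Na2S2O4 in EtOAc–H2O restores the hydroquinone and gives 21.

Further compounds
F1 | step 8 | (S)-tert-butyl(hept-6-en-2-yloxy)dimethylsilane | C[C@@H](CCCC=C)O[Si](C)(C)C(C)(C)C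
F2 | step 8 | tert-butyldimethyl{[(2S)-5-(oxiran-2-yl)pentan-2-yl]oxy}silane, both oxirane epimers | C[C@@H](CCCC1CO1)O[Si](C)(C)C(C)(C)C
F3 | step 8 | tert-butyldimethyl({(S)-5-[(R)-oxiran-2-yl]pentan-2-yl}oxy)silane | C[C@@H](CCC[C@@H]1CO1)O[Si](C)(C)C(C)(C)C
F4 | step 8 | N,N-diethyl-2,5-dimethoxybenzamide | CCN(CC)C(=O)c1cc(OC)ccc1OC
F5 | step 8 | [2-(diethylcarbamoyl)-3,6-dimethoxyphenyl]lithium | [Li]c1c(OC)ccc(OC)c1C(=O)N(CC)CC
F6 | step 8 | 2-[(2R,6S)-6-(tert-butyldimethylsilyloxy)-2-hydroxyheptyl]-N,N-diethyl-3,6-dimethoxybenzamide | C[C@@H](CCC[C@@H](O)Cc1c(OC)ccc(OC)c1C(=O)N(CC)CC)O[Si](C)(C)C(C)(C)C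
F7 | step 8 | (R)-3-[(S)-4-hydroxypentyl]-5,8-dimethoxyisochroman-1-one | C[C@@H](CCC[C@@H]1Cc2c(OC)ccc(OC)c2C(=O)O1)O
F8 | step 8 | 4-{[(S)-5-[(R)-5,8-dimethoxy-1-oxoisochroman-3-yl]pentan-2-yl]oxy}-4-oxobutanoic acid | C[C@@H](CCC[C@@H]1Cc2c(OC)ccc(OC)c2C(=O)O1)OC(=O)CCC(=O)O
F9 | step 4 | tert-butyl (2S)-5-(oxiran-2-yl)pentan-2-yl succinate, both oxirane epimers | C[C@@H](CCCC1CO1)OC(=O)CCC(=O)OC(C)(C)C
F10 | step 4 | tert-butyl (S)-5-[(R)-oxiran-2-yl]pentan-2-yl succinate | C[C@@H](CCC[C@@H]1CO1)OC(=O)CCC(=O)OC(C)(C)C
F11 | step 4 | tert-butyl (2S,6R)-10-ethoxy-6-hydroxy-10-oxodec-8-yn-2-yl succinate | C[C@@H](CCC[C@@H](O)CC#CC(=O)OCC)OC(=O)CCC(=O)OC(C)(C)C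
F12 | step 4 | tert-butyl (2S,6R,8Z)-10-ethoxy-6-hydroxy-10-oxodec-8-en-2-yl succinate | C[C@@H](CCC[C@@H](O)C/C=C\C(=O)OCC)OC(=O)CCC(=O)OC(C)(C)C
F13 | step 9 | tert-butyl (S)-5-[(R)-1,5,8-trioxo-3,4,5,8-tetrahydro-1H-isochromen-3-yl]pentan-2-yl succinate | C[C@@H](CCC[C@@H]1CC2=C(C(=O)O1)C(=O)C=CC2=O)OC(=O)CCC(=O)OC(C)(C)C
F14 | step 9 | 4-oxo-4-{[(S)-5-[(R)-1,5,8-trioxo-3,4,5,8-tetrahydro-1H-isochromen-3-yl]pentan-2-yl]oxy}butanoic acid | C[C@@H](CCC[C@@H]1CC2=C(C(=O)O1)C(=O)C=CC2=O)OC(=O)CCC(=O)O
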